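## Retrosynthetic overview

- Target 25 ⇐ removal of the tert-butyl ester and silyl ether ⇐ C7 allylic hydroxylation of the 6β-benzoate ⇐ α-face reduction and benzoylation of a C6 ketone unmasked from an enol ether.
- Side chain ⇐ sp3–sp2 Suzuki–Miyaura coupling of a C9 vinyl group (from the C11 ester) with an (E)-vinyl iodide.
- Ring B (formed second) ⇐ catalytic asymmetric [4+2] of a ring A 2-ethoxydiene with ethyl buta-2,3-dienoate; it forms C9–C10 and C7–C8, sets C9 and C10, and delivers the 8(17)-methylene and the masked C6 ketone.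
- Ring A (formed first) ⇐ organocatalytic Michael addition of an α-methyl β-keto ester to acrolein (sets C4) with aldol condensation; enol triflate and Stille coupling then give the diene.

Assumption: atom labels C1–C20 follow labdane numbering; 1, 3, 8, 10 and 14 are taken as purchasable; the catalyst antipodes in steps 2 and 5 are those that give the drawn configurations.

## Route

Step 1
Reactants: 1 tert-butyl 3-oxopentanoate
Product: 2 tert-butyl 2-methyl-3-oxopentanoate
Conditions: MeI (1.05 equiv), K2CO3, acetone, 50 °C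
Reagents that add atoms: iodomethane CI
Why: C-alkylation of the doubly activated methylene (β-keto ester alkylation); 2 is a racemate whose α-centre is erased by enolisation in step 2, so no fixed stereocentre exists yet.

Step 2
Reactants: 2 tert-butyl 2-methyl-3-oxopentanoate; 3 acrolein
Product: 5 tert-butyl (1S)-1,3-dimethyl-2-oxocyclohex-3-ene-1-carboxylate, via Michael aldehyde 4 (not isolated)
Conditions: 9-O-(phenanthren-9-yl)cupreine or -cupreidine (10 mol%, pseudoenantiomer chosen for (S)-4), CH2Cl2, −24 °C; then pyrrolidinium trifluoroacetate (20 mol%), 40 °C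
Reagents that add atoms: none
Why: bifunctional 6'-hydroxy cinchona catalysis (quinuclidine pairs with the enolate, the phenol hydrogen-bonds to acrolein) gives an enantioselective Michael addition that sets the quaternary C4 centre (S), the first stereocentre, and amine-salt-catalysed intramolecular aldol condensation of the ethyl ketone onto the aldehyde closes ring A (Robinson-type annulation).

Step 3
Reactants: 5 tert-butyl (1S)-1,3-dimethyl-2-oxocyclohex-3-ene-1-carboxylate
Product: 7 tert-butyl (1S)-1,3-dimethyl-2-{[(trifluoromethyl)sulfonyl]oxy}cyclohex-2-ene-1-carboxylate, via lithium enolate 6 (not isolated)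
Conditions: LiBH(sBu)3, THF, −78 °C; then PhNTf2, −78 → 0 °C
Reagents that add atoms: N-phenylbis(trifluoromethanesulfonimide) O=S(=O)(N(c1ccccc1)S(=O)(=O)C(F)(F)F)C(F)(F)F
Why: 1,4-hydride addition to the β-unsubstituted enone gives the tetrasubstituted enolate regiospecifically and O-sulfonylation traps it as the C5=C10 enol triflate (reductive triflation); C4 is quaternary and untouched.

Step 4
Reactants: 7 enol triflate; 8 tributyl(1-ethoxyethenyl)stannane
Product: 9 tert-butyl (1S)-2-(1-ethoxyethenyl)-1,3-dimethylcyclohex-2-ene-1-carboxylate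
Conditions: Pd(PPh3)4 (5 mol%), LiCl (3 equiv), THF, 65 °C
Reagents that add atoms: none
Why: Stille coupling of a hindered cyclohexenyl triflate, well known for 2,6,6-trisubstituted cyclohexenyl triflates, attaches C6 and C7 as an electron-rich 2-ethoxydiene.

Step 5
Reactants: 9 ring A 2-ethoxydiene; 10 ethyl buta-2,3-dienoate
Product: 11 1-tert-butyl 5-ethyl (1S,4aR,5R)-8-ethoxy-1,4a-dimethyl-6-methylidene-1,2,3,4,4a,5,6,7-octahydronaphthalene-1,5-dicarboxylate
Conditions: chiral IDPi acid (imidodiphosphorimidate from two 3,3'-diaryl-BINOL units, N-triflyl; 5 mol%), Me2C=C(OMe)OSiMe3 (10 mol%), 10 (2 equiv), toluene, −60 → −30 °C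
Reagents that add atoms: none
Why: Proposed new method: a confined chiral silylium–imidodiphosphorimidate ion pair activates the allenoate carbonyl so that its α,β-double bond adds across the 2-ethoxydiene in an asynchronous endo [4+2] (C7–C8 bond leading, then C9–C10 closure at the tetrasubstituted terminus), with the catalyst antipode matched to C4 so that the dienophile comes from the face opposite the pseudoaxial CO2tBu and the ester sits endo, which sets C10 (R) and C9 (R, C11 trans to the angular methyl) and leaves the 8(17)-methylene and the C5=C6 enol ether; the closest known reactions are silylium/IDPi-catalysed Diels–Alder reactions of α,β-unsaturated esters with simple dienes and the thermal cycloadditions of 2,6,6-trimethyl-1-vinylcyclohexene with acetylenic esters, whereas an allenoate with a tetrasubstituted 2-alkoxydiene under this catalysis has not been shown.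

Step 6
Reactants: 11 cycloadduct
Product: 13 tert-butyl (1S,4aR,5R)-5-ethenyl-8-ethoxy-1,4a-dimethyl-6-methylidene-1,2,3,4,4a,5,6,7-octahydronaphthalene-1-carboxylate, via aldehyde 12 (not isolated)
Conditions: iBu2AlH (1.1 equiv), CH2Cl2, −78 °C; then Ph3P=CH2 (from Ph3PCH3Br, KN(SiMe3)2), THF, −78 → 0 °C
Reagents that add atoms: methyltriphenylphosphonium bromide C[P+](c1ccccc1)(c1ccccc1)c1ccccc1.[Br-]
Why: half-reduction of the ethyl ester (the neopentyl tert-butyl ester is inert at −78 °C) and in-flask Wittig methylenation give the C11=C12 vinyl group without isolating the epimerisable β,γ-unsaturated aldehyde.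

Step 7
Reactants: 14 but-2-yn-1-ol
Product: 15 (but-2-yn-1-yloxy)(tert-butyl)diphenylsilane
Conditions: TBDPSCl, imidazole, DMF, 0 °C → rt
Reagents that add atoms: tert-butyl(chloro)diphenylsilane CC(C)(C)[Si](Cl)(c1ccccc1)c1ccccc1
Why: standard silylation of a primary alcohol; the TBDPS ether survives the later dilute-acid hydrolysis.

Step 8
Reactants: 15 silyl ether of but-2-yn-1-ol
Product: 17 tert-butyl{[(2E)-3-iodobut-2-en-1-yl]oxy}diphenylsilane, via vinylzirconocene 16 (not isolated)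
Conditions: Cp2Zr(H)Cl (2.2 equiv), THF, 50 °C; then I2, 0 °C
Reagents that add atoms: iodine II
Why: syn-hydrozirconation with excess reagent equilibrates to the less hindered vinylzirconium (Zr on the methyl-bearing carbon) and iodinolysis with retention gives the (E)-iodide, which fixes the 13E geometry.

Step 9
Reactants: 13 C9-vinyl compound; 17 (E)-vinyl iodide
Product: 19 tert-butyl (1S,4aR,5R)-5-[(3E)-5-{[tert-butyl(diphenyl)silyl]oxy}-3-methylpent-3-en-1-yl]-8-ethoxy-1,4a-dimethyl-6-methylidene-1,2,3,4,4a,5,6,7-octahydronaphthalene-1-carboxylate, via alkylborane 18 (not isolated)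
Conditions: (Sia)2BH [bis(3-methylbutan-2-yl)borane, from BH3·SMe2 and 2-methylbut-2-ene], THF, 0 °C; then 17, PdCl2(dppf) (5 mol%), AsPh3, Cs2CO3, DMF/H2O, rt
Reagents that add atoms: none
Why: the bulky dialkylborane hydroborates the monosubstituted vinyl group (boron at C12) in preference to the 1,1-disubstituted methylene and the tetrasubstituted enol ether, and B-alkyl Suzuki–Miyaura coupling forms C12–C13 with retention of the (E)-alkene.

Step 10
Reactants: 19 coupled enol ether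
Product: 21 tert-butyl (1S,4aR,5R,8R,8aR)-5-[(3E)-5-{[tert-butyl(diphenyl)silyl]oxy}-3-methylpent-3-en-1-yl]-8-hydroxy-1,4a-dimethyl-6-methylidenedecahydronaphthalene-1-carboxylate, via ketone 20 (not isolated)
Conditions: HCl (0.1 M, cat.), THF/H2O, 0 °C; then CeCl3·7H2O, NaBH4, MeOH, −40 °C
Reagents that add atoms: water O
Why: enol ether hydrolysis protonates C5 from the α-face, away from the two β-axial groups (C20 methyl and CO2tBu), to give the trans-fused C6 ketone (C5 R, also the thermodynamic epimer), and hydride then attacks the ketone from the open α-face to give the axial 6β-alcohol (C6 set); cold, immediate reduction limits conjugation of the β,γ-enone and attack of the alkoxide on the tert-butyl ester.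

Step 11
Reactants: 21 6β-alcohol
Product: 22 tert-butyl (1S,4aR,5R,8R,8aR)-8-(benzoyloxy)-5-[(3E)-5-{[tert-butyl(diphenyl)silyl]oxy}-3-methylpent-3-en-1-yl]-1,4a-dimethyl-6-methylidenedecahydronaphthalene-1-carboxylate
Conditions: BzOTf (1.5 equiv), pyridine, CH2Cl2, −78 → 0 °C
Reagents that add atoms: benzoyl trifluoromethanesulfonate O=C(OS(=O)(=O)C(F)(F)F)c1ccccc1
Why: the N-benzoylpyridinium triflate formed in the flask is a strong enough acylating agent for the 1,3-diaxially hindered 6β-hydroxyl, and the neutral alcohol (no alkoxide) does not lactonise onto C19 (O-acylation).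

Step 12
Reactants: 22 6β-benzoate
Product: 23 tert-butyl (1S,4aR,5S,7S,8S,8aR)-8-(benzoyloxy)-5-[(3E)-5-{[tert-butyl(diphenyl)silyl]oxy}-3-methylpent-3-en-1-yl]-7-hydroxy-1,4a-dimethyl-6-methylidenedecahydronaphthalene-1-carboxylate
Conditions: SeO2 (30 mol%), tBuOOH (3 equiv), CH2Cl2, 0 °C → rt
Reagents that add atoms: tert-butyl hydroperoxide CC(C)(C)OO; selenium dioxide O=[Se]=O
Why: selenium dioxide allylic hydroxylation: the ene step at the 8(17)-alkene removes the axial H-7α and the [2,3]-shift returns oxygen to C7 on the α-face, anti to the adjacent axial benzoate (7S, trans-diaxial), while the side-chain alkene is deactivated by its allylic silyloxy group and the equatorial H-9 is not aligned.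

Step 13
Reactants: 23 7α-alcohol
Product: 25 (1S,4aR,5S,7S,8S,8aR)-8-(benzoyloxy)-7-hydroxy-5-[(3E)-5-hydroxy-3-methylpent-3-en-1-yl]-1,4a-dimethyl-6-methylidenedecahydronaphthalene-1-carboxylic acid, via silylated ester 24 (not isolated)
Conditions: TMSOTf (4 equiv), 2,6-lutidine, CH2Cl2, 0 °C; then HF·pyridine, THF, 0 °C → rt
Reagents that add atoms: none
Why: silylation of the ester carbonyl expels isobutene without free protic acid (the exocyclic alkene and allylic alcohols are spared), and fluoride then cleaves the silyl ester, the C7 silyl ether and the TBDPS ether while the hindered benzoate stays.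

## Compound list

1 | tert-butyl 3-oxopentanoate | CCC(=O)CC(=O)OC(C)(C)C | starting material
2 | tert-butyl 2-methyl-3-oxopentanoate (racemic, stereolabile) | CCC(=O)C(C)C(=O)OC(C)(C)C | intermediate
3 | acrolein (prop-2-enal) | C=CC=O | starting material
4 | tert-butyl (2S)-2-methyl-3-oxo-2-(3-oxopropyl)pentanoate | O=CCC[C@](C)(C(=O)OC(C)(C)C)C(=O)CC | intermediate
5 | tert-butyl (1S)-1,3-dimethyl-2-oxocyclohex-3-ene-1-carboxylate | CC1=CCC[C@](C)(C(=O)OC(C)(C)C)C1=O | intermediate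
6 | lithium (6S)-6-(tert-butoxycarbonyl)-2,6-dimethylcyclohex-1-en-1-olate | CC1=C([O-])[C@@](C)(C(=O)OC(C)(C)C)CCC1.[Li+] | intermediate
7 | tert-butyl (1S)-1,3-dimethyl-2-{[(trifluoromethyl)sulfonyl]oxy}cyclohex-2-ene-1-carboxylate | CC1=C(OS(=O)(=O)C(F)(F)F)[C@@](C)(C(=O)OC(C)(C)C)CCC1 | intermediate
8 | tributyl(1-ethoxyethenyl)stannane | CCCC[Sn](CCCC)(CCCC)C(=C)OCC | starting material
9 | tert-butyl (1S)-2-(1-ethoxyethenyl)-1,3-dimethylcyclohex-2-ene-1-carboxylate | CCOC(=C)C1=C(C)CCC[C@]1(C)C(=O)OC(C)(C)C | intermediate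
10 | ethyl buta-2,3-dienoate | C=C=CC(=O)OCC | starting material
11 | 1-tert-butyl 5-ethyl (1S,4aR,5R)-8-ethoxy-1,4a-dimethyl-6-methylidene-1,2,3,4,4a,5,6,7-octahydronaphthalene-1,5-dicarboxylate | C=C1[C@@H](C(=O)OCC)[C@@]2(C)CCC[C@](C)(C(=O)OC(C)(C)C)C2=C(OCC)C1 | intermediate
12 | tert-butyl (1S,4aR,5R)-8-ethoxy-5-formyl-1,4a-dimethyl-6-methylidene-1,2,3,4,4a,5,6,7-octahydronaphthalene-1-carboxylate | C=C1[C@@H](C=O)[C@@]2(C)CCC[C@](C)(C(=O)OC(C)(C)C)C2=C(OCC)C1 | intermediate
13 | tert-butyl (1S,4aR,5R)-5-ethenyl-8-ethoxy-1,4a-dimethyl-6-methylidene-1,2,3,4,4a,5,6,7-octahydronaphthalene-1-carboxylate | C=C1[C@@H](C=C)[C@@]2(C)CCC[C@](C)(C(=O)OC(C)(C)C)C2=C(OCC)C1 | intermediate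
14 | but-2-yn-1-ol | CC#CCO | starting material
15 | (but-2-yn-1-yloxy)(tert-butyl)diphenylsilane | CC#CCO[Si](c1ccccc1)(c1ccccc1)C(C)(C)C | intermediate
16 | chlorobis(cyclopentadienyl)[(2E)-4-{[tert-butyl(diphenyl)silyl]oxy}but-2-en-2-yl]zirconium | Cl[Zr](C1C=CC=C1)(C1C=CC=C1)/C(C)=C/CO[Si](c1ccccc1)(c1ccccc1)C(C)(C)C | intermediate
17 | tert-butyl{[(2E)-3-iodobut-2-en-1-yl]oxy}diphenylsilane | I/C(C)=C/CO[Si](c1ccccc1)(c1ccccc1)C(C)(C)C | intermediate
18 | tert-butyl (1S,4aR,5R)-5-{2-[bis(3-methylbutan-2-yl)boranyl]ethyl}-8-ethoxy-1,4a-dimethyl-6-methylidene-1,2,3,4,4a,5,6,7-octahydronaphthalene-1-carboxylate | C=C1[C@@H](CCB(C(C)C(C)C)C(C)C(C)C)[C@@]2(C)CCC[C@](C)(C(=O)OC(C)(C)C)C2=C(OCC)C1 | intermediate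
19 | tert-butyl (1S,4aR,5R)-5-[(3E)-5-{[tert-butyl(diphenyl)silyl]oxy}-3-methylpent-3-en-1-yl]-8-ethoxy-1,4a-dimethyl-6-methylidene-1,2,3,4,4a,5,6,7-octahydronaphthalene-1-carboxylate | C=C1[C@@H](CC/C(C)=C/CO[Si](c3ccccc3)(c3ccccc3)C(C)(C)C)[C@@]2(C)CCC[C@](C)(C(=O)OC(C)(C)C)C2=C(OCC)C1 | intermediate
20 | tert-butyl (1S,4aR,5R,8aR)-5-[(3E)-5-{[tert-butyl(diphenyl)silyl]oxy}-3-methylpent-3-en-1-yl]-1,4a-dimethyl-6-methylidene-8-oxodecahydronaphthalene-1-carboxylate | C=C1[C@@H](CC/C(C)=C/CO[Si](c3ccccc3)(c3ccccc3)C(C)(C)C)[C@@]2(C)CCC[C@](C)(C(=O)OC(C)(C)C)[C@@H]2C(=O)C1 | intermediate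
21 | tert-butyl (1S,4aR,5R,8R,8aR)-5-[(3E)-5-{[tert-butyl(diphenyl)silyl]oxy}-3-methylpent-3-en-1-yl]-8-hydroxy-1,4a-dimethyl-6-methylidenedecahydronaphthalene-1-carboxylate (6β-OH) | C=C1[C@@H](CC/C(C)=C/CO[Si](c3ccccc3)(c3ccccc3)C(C)(C)C)[C@@]2(C)CCC[C@](C)(C(=O)OC(C)(C)C)[C@@H]2[C@H](O)C1 | intermediate
22 | tert-butyl (1S,4aR,5R,8R,8aR)-8-(benzoyloxy)-5-[(3E)-5-{[tert-butyl(diphenyl)silyl]oxy}-3-methylpent-3-en-1-yl]-1,4a-dimethyl-6-methylidenedecahydronaphthalene-1-carboxylate | C=C1[C@@H](CC/C(C)=C/CO[Si](c3ccccc3)(c3ccccc3)C(C)(C)C)[C@@]2(C)CCC[C@](C)(C(=O)OC(C)(C)C)[C@@H]2[C@H](OC(=O)c3ccccc3)C1 | intermediate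
23 | tert-butyl (1S,4aR,5S,7S,8S,8aR)-8-(benzoyloxy)-5-[(3E)-5-{[tert-butyl(diphenyl)silyl]oxy}-3-methylpent-3-en-1-yl]-7-hydroxy-1,4a-dimethyl-6-methylidenedecahydronaphthalene-1-carboxylate | C=C1[C@@H](CC/C(C)=C/CO[Si](c3ccccc3)(c3ccccc3)C(C)(C)C)[C@@]2(C)CCC[C@](C)(C(=O)OC(C)(C)C)[C@@H]2[C@H](OC(=O)c3ccccc3)[C@H]1O | intermediate
24 | trimethylsilyl (1S,4aR,5S,7S,8S,8aR)-8-(benzoyloxy)-5-[(3E)-5-{[tert-butyl(diphenyl)silyl]oxy}-3-methylpent-3-en-1-yl]-1,4a-dimethyl-6-methylidene-7-[(trimethylsilyl)oxy]decahydronaphthalene-1-carboxylate | C=C1[C@@H](CC/C(C)=C/CO[Si](c3ccccc3)(c3ccccc3)C(C)(C)C)[C@@]2(C)CCC[C@](C)(C(=O)O[Si](C)(C)C)[C@@H]2[C@H](OC(=O)c3ccccc3)[C@H]1O[Si](C)(C)C | intermediate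
25 | (1S,4aR,5S,7S,8S,8aR)-8-(benzoyloxy)-7-hydroxy-5-[(3E)-5-hydroxy-3-methylpent-3-en-1-yl]-1,4a-dimethyl-6-methylidenedecahydronaphthalene-1-carboxylic acid (CNP0149011.1) | C=C1[C@@H](CC/C(C)=C/CO)[C@@]2(C)CCC[C@](C)(C(=O)O)[C@@H]2[C@H](OC(=O)c2ccccc2)[C@H]1O | target

## Step count and risks

Total step count: 13. Longest linear sequence: 11 (steps 1–6 and 9–13; steps 7–8 make the side-chain iodide).

The three steps most likely to fail:

Step 5, the proposed new cycloaddition. The tetrasubstituted diene terminus may not react, the allenoate may close through its γ-carbon instead of C9, or the silylium catalyst may cleave the tert-butyl ester. The fallback uses known chemistry, sets out from 9 and comes back at 11. Ethyl (2E)-4-bromobut-2-enoate is converted with PhSeNa into the allene equivalent ethyl (2E)-4-(phenylselanyl)but-2-enoate F1, which has only one reactive double bond. Uncatalysed cycloaddition with 9 (neat, 120 °C, sealed tube, or 12 kbar in CH2Cl2), of the kind known for 2,6,6-trimethyl-1-vinylcyclohexene, gives under substrate control the selenide cycloadduct F2 (ester endo, 5,6-trans). Oxidation with H2O2/pyridine and syn-elimination of the selenoxide installs the 8(17)-methylene and returns 11 after separation of diastereomers.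

Step 9, the chemoselective hydroboration and B-alkyl coupling. The exocyclic methylene may compete for the borane, or the hindered primary alkylborane may transfer poorly. The fallback sets out from aldehyde 12 (the iBu2AlH stage of step 6 quenched and the aldehyde isolated) and comes back at 19. Wittig reaction with Ph3P=CHC(O)CH3 gives the (E)-enone F3, conjugate reduction with [(Ph3P)CuH]6 gives the methyl ketone F4, and Horner–Wadsworth–Emmons reaction with (EtO)2P(O)CH2CO2Et/NaH gives the (E)-enoate F5 (minor Z isomer removed). Reduction with iBu2AlH at −78 °C gives the allylic alcohol F6, and TBDPSCl/imidazole gives 19.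

Step 12, the allylic hydroxylation. The C7 epimer ratio, over-oxidation to the enone and attack on the side-chain alkene are all uncertain. The fallback puts the C7 oxygen in by enolate chemistry before the ketone is reduced; it sets out from ketone 20 (isolated after the hydrolysis stage of step 10) and comes back at 25. TBSOTf/Et3N gives the silyl dienol ether F7, and dimethyldioxirane from the α-face with 1,4-silyl shift (Rubottom oxidation) gives the 7α-silyloxy ketone F8. NaBH4/CeCl3 gives the 6β-alcohol F9, BzOTf/pyridine gives the benzoate F10, and the conditions of step 13 remove the tert-butyl ester and both silyl ethers to give 25.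

## Further compounds

F1 | step 5 | ethyl (2E)-4-(phenylselanyl)but-2-enoate | CCOC(=O)/C=C/C[Se]c1ccccc1
F2 | step 5 | 1-tert-butyl 5-ethyl (1S,4aR,5R,6S)-8-ethoxy-1,4a-dimethyl-6-[(phenylselanyl)methyl]-1,2,3,4,4a,5,6,7-octahydronaphthalene-1,5-dicarboxylate | c3ccccc3[Se]C[C@@H]1[C@@H](C(=O)OCC)[C@@]2(C)CCC[C@](C)(C(=O)OC(C)(C)C)C2=C(OCC)C1
F3 | step 9 | tert-butyl (1S,4aR,5R)-8-ethoxy-1,4a-dimethyl-6-methylidene-5-[(1E)-3-oxobut-1-en-1-yl]-1,2,3,4,4a,5,6,7-octahydronaphthalene-1-carboxylate | C=C1[C@@H](/C=C/C(C)=O)[C@@]2(C)CCC[C@](C)(C(=O)OC(C)(C)C)C2=C(OCC)C1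
F4 | step 9 | tert-butyl (1S,4aR,5R)-8-ethoxy-1,4a-dimethyl-6-methylidene-5-(3-oxobutyl)-1,2,3,4,4a,5,6,7-octahydronaphthalene-1-carboxylate | C=C1[C@@H](CCC(C)=O)[C@@]2(C)CCC[C@](C)(C(=O)OC(C)(C)C)C2=C(OCC)C1
F5 | step 9 | tert-butyl (1S,4aR,5R)-8-ethoxy-5-[(3E)-5-ethoxy-3-methyl-5-oxopent-3-en-1-yl]-1,4a-dimethyl-6-methylidene-1,2,3,4,4a,5,6,7-octahydronaphthalene-1-carboxylate | C=C1[C@@H](CC/C(C)=C/C(=O)OCC)[C@@]2(C)CCC[C@](C)(C(=O)OC(C)(C)C)C2=C(OCC)C1
F6 | step 9 | tert-butyl (1S,4aR,5R)-8-ethoxy-5-[(3E)-5-hydroxy-3-methylpent-3-en-1-yl]-1,4a-dimethyl-6-methylidene-1,2,3,4,4a,5,6,7-octahydronaphthalene-1-carboxylate | C=C1[C@@H](CC/C(C)=C/CO)[C@@]2(C)CCC[C@](C)(C(=O)OC(C)(C)C)C2=C(OCC)C1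
F7 | step 12 | tert-butyl (1S,4aR,5R,8aR)-8-{[tert-butyl(dimethyl)silyl]oxy}-5-[(3E)-5-{[tert-butyl(diphenyl)silyl]oxy}-3-methylpent-3-en-1-yl]-1,4a-dimethyl-6-methylidene-1,2,3,4,4a,5,6,8a-octahydronaphthalene-1-carboxylate | C=C1[C@@H](CC/C(C)=C/CO[Si](c3ccccc3)(c3ccccc3)C(C)(C)C)[C@@]2(C)CCC[C@](C)(C(=O)OC(C)(C)C)[C@@H]2C(O[Si](C)(C)C(C)(C)C)=C1
F8 | step 12 | tert-butyl (1S,4aR,5S,7S,8aR)-7-{[tert-butyl(dimethyl)silyl]oxy}-5-[(3E)-5-{[tert-butyl(diphenyl)silyl]oxy}-3-methylpent-3-en-1-yl]-1,4a-dimethyl-6-methylidene-8-oxodecahydronaphthalene-1-carboxylate | C=C1[C@@H](CC/C(C)=C/CO[Si](c3ccccc3)(c3ccccc3)C(C)(C)C)[C@@]2(C)CCC[C@](C)(C(=O)OC(C)(C)C)[C@@H]2C(=O)[C@H]1O[Si](C)(C)C(C)(C)C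
F9 | step 12 | tert-butyl (1S,4aR,5S,7S,8S,8aR)-7-{[tert-butyl(dimethyl)silyl]oxy}-5-[(3E)-5-{[tert-butyl(diphenyl)silyl]oxy}-3-methylpent-3-en-1-yl]-8-hydroxy-1,4a-dimethyl-6-methylidenedecahydronaphthalene-1-carboxylate | C=C1[C@@H](CC/C(C)=C/CO[Si](c3ccccc3)(c3ccccc3)C(C)(C)C)[C@@]2(C)CCC[C@](C)(C(=O)OC(C)(C)C)[C@@H]2[C@H](O)[C@H]1O[Si](C)(C)C(C)(C)C
F10 | step 12 | tert-butyl (1S,4aR,5S,7S,8S,8aR)-8-(benzoyloxy)-7-{[tert-butyl(dimethyl)silyl]oxy}-5-[(3E)-5-{[tert-butyl(diphenyl)silyl]oxy}-3-methylpent-3-en-1-yl]-1,4a-dimethyl-6-methylidenedecahydronaphthalene-1-carboxylate | C=C1[C@@H](CC/C(C)=C/CO[Si](c3ccccc3)(c3ccccc3)C(C)(C)C)[C@@]2(C)CCC[C@](C)(C(=O)OC(C)(C)C)[C@@H]2[C@H](OC(=O)c3ccccc3)[C@H]1O[Si](C)(C)C(C)(C)C
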